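## Plan

- Retrosynthetic cuts, in order: O2–C3 (pyran, 6-endo addition of the C1 hydroxyl to a C4a alkyne); C4a–C4 (Sonogashira coupling of a ring A enol triflate with the side-chain enyne); C5–Cl and C4a–O (chloro-1,3-dione); C8a–C1 (anti SN2' opening of a C5–C6 vinyl epoxide); C7–O and C8–O (dioxygenase).
- Enabling feature: ring A (C4a, C5, C6, C7, C8, C8a) carries a cis-diol on the quaternary C7 (OH, CH3, beside the C6 ketone) and on C8. This is the ipso,ortho cis-dihydrodiol of benzoic acid with CO2H reduced to CH3; its diene leaves C6 for oxygen, C8a and C4a for carbon and C5 for chlorine.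
- Forward order: ring A comes from benzoic acid; CO2H becomes the C7 methyl; endoperoxide, then vinyl epoxide, then C8a hydroxymethyl; C6/C4a are oxidised to the chloro-dione enol triflate. The oxolane of the side chain closes by epoxide opening, the fragments are joined at C4a–C4, and the pyran ring closes last.
- Stereochemistry: C7 and C8 from the enzyme; C8a relayed from them (O2 anti to the acetonide, silylmethyl anti to the epoxide); C3' from an Evans alkylation; C2' and the carbinol carbon from one Sharpless epoxidation (retention at one carbon, inversion at the other); the E alkene from a Takai olefination.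

Key step: step 1

Remark: ring A locants follow the target (C4a, C5, C6, C7, C8, C8a; C1 is the carbon on C8a; C2', C3' are oxolane carbons). α is the face of ring A that bears the C7 and C8 oxygens, β the opposite face. Compound 16 is drawn as the diketone and 17 as one enol.

## Route

Step 1
Reactants: 1 benzoic acid (fed as sodium benzoate)
Product: 2 (1S,2R)-1,2-dihydroxycyclohexa-3,5-diene-1-carboxylic acid
Conditions: growing whole cells of Cupriavidus necator (Ralstonia eutropha) B9 (benzoate 1,2-dioxygenase active, diol dehydrogenase absent), fructose, mineral medium, air, 30 °C, pH 7; then pH 3, EtOAc extraction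
Reagents that add atoms: dioxygen, O=O
Why: Benzoate 1,2-dioxygenase is a Rieske non-heme iron dioxygenase: electrons from NADH reach a mononuclear divalent iron site, where O2 is bound and reduced to an iron-bound oxidant that transfers both oxygen atoms suprafacially to C1 (ipso) and C2 (ortho) of the bound benzoate. The closest known reaction type is the arene cis-dihydroxylation of toluene or chlorobenzene by related dioxygenases, and the ipso,ortho mode on benzoate with a B9-type mutant is itself established. No ring is closed: two C–O bonds (the later C7–O and C8–O) form and the arene is dearomatised to a cyclohexadiene. Both new stereocentres, C1 (S) and C2 (R), are set by the chiral active site, which holds the carboxylate-anchored ring in one orientation and delivers both oxygens to one face, hence the cis relationship and a single enantiomer. The step needs 1,2- rather than 2,3-regiochemistry, which the carboxylate binding mode secures, and it needs the diol to persist, which the missing diol dehydrogenase secures, since the wild type would decarboxylate it to catechol. Once CO2H has become CH3 these centres are (7R,8R) of the target.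

Step 2
Reactants: 2 (1S,2R)-1,2-dihydroxycyclohexa-3,5-diene-1-carboxylic acid
Product: 3 (3aS,7aR)-2,2-dimethyl-3a,7a-dihydro-1,3-benzodioxole-3a-carboxylic acid
Conditions: 2,2-dimethoxypropane, TsOH·H2O (cat.), acetone, 0 °C to rt; Et3N quench
Reagents that add atoms: 2,2-dimethoxypropane, COC(C)(C)OC
Why: Acid-catalysed transketalisation (acetonide formation) should tie the cis-diol into a dioxolane faster than the diol dehydrates, masking both hydroxyls and making the α face the hindered face of the diene.

Step 3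
Reactants: 3 acetonide acid
Product: 4 [(3aR,7aR)-2,2-dimethyl-3a,7a-dihydro-1,3-benzodioxol-3a-yl]methanol
Conditions: LiAlH4, THF, 0 °C to rt; aqueous NaOH work-up
Reagents that add atoms: none
Why: LiAlH4 reduction of a carboxylic acid to the primary alcohol, with the unconjugated diene and the acetal inert to hydride.

Step 4
Reactants: 4 primary alcohol
Product: 6 (3aS,7aR)-2,2,3a-trimethyl-3a,7a-dihydro-1,3-benzodioxole, via neopentyl triflate 5 (not isolated)
Conditions: Tf2O, 2,6-lutidine, CH2Cl2, −78 °C; crude 5, LiEt3BH, THF, −78 to 0 °C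
Reagents that add atoms: none
Why: Deoxygenation by sulfonate displacement: a triflate is reactive enough for SN2 hydride delivery from LiEt3BH at a neopentyl carbon that has no β-hydrogen to eliminate, so the carboxyl carbon should become the C7 methyl without touching either stereocentre.

Step 5
Reactants: 6 C7-methyl diene acetonide
Product: 7 6β,8aβ-epidioxy-7α,8α-(isopropylidenedioxy)-7β-methylcyclohex-4a-ene (2,3-dioxabicyclo[2.2.2]oct-5-ene core)
Conditions: O2, tetraphenylporphyrin (cat.), visible light, CH2Cl2, −30 °C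
Reagents that add atoms: dioxygen, O=O
Why: Singlet-oxygen [4+2] cycloaddition across C6 and C8a of the cis-locked diene, expected from the β face because the α face is covered by the dioxolane, which places both new C–O bonds anti to the diol oxygens.

Step 6
Reactants: 7 endoperoxide
Product: 8 5β,6β-epoxy-7α,8α-(isopropylidenedioxy)-7β-methylcyclohex-4a(8a)-ene
Conditions: PPh3, CH2Cl2, 0 °C to rt
Reagents that add atoms: none
Why: Deoxygenation of an unsaturated bicyclic endoperoxide by a trivalent phosphorus compound: PPh3 should attack the less hindered peroxide oxygen (on C8a; the one on C6 is flanked by the quaternary C7 and its β-methyl), and the C6 alkoxide then closes onto C5 in an SN2' manner with loss of Ph3P=O, so the epoxide keeps the β orientation and sits at C5–C6 beside a C4a=C8a alkene.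

Step 7
Reactants: 8 vinyl epoxide; 9 (chloromethyl)isopropoxydimethylsilane
Product: 12 8aα-(hydroxymethyl)-7α,8α-(isopropylidenedioxy)-7β-methylcyclohex-4a-en-6β-ol, via Grignard reagent 10 (not isolated), via silylmethyl allylic alcohol 11 (not isolated)
Conditions: 9, Mg, THF, reflux; then CuI (10 mol %), 8, THF, −30 to 0 °C; NH4Cl (aq); crude 11, KF, KHCO3, 30 % H2O2, THF/MeOH, rt
Reagents that add atoms: hydrogen peroxide, OO
Why: Copper-catalysed SN2' opening of a cyclic vinyl epoxide by the Grignard reagent should add the silylmethyl group to C8a anti to the epoxide oxygen, that is on the α face cis to the C8 oxygen, with the alkene moving to C4a=C5, and Tamao oxidation then converts the C–Si bond into C–OH.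

Step 8
Reactants: 12 diol
Product: 13 8aα-[(tert-butyldimethylsilyloxy)methyl]-7α,8α-(isopropylidenedioxy)-7β-methylcyclohex-4a-en-6β-ol
Conditions: TBSCl, imidazole, CH2Cl2, 0 °C
Reagents that add atoms: tert-butyldimethylsilyl chloride, CC(C)(C)[Si](C)(C)Cl
Why: Selective silylation of the primary C1 hydroxyl over the secondary C6 hydroxyl, which is shielded by the adjacent quaternary C7.

Step 9
Reactants: 13 allylic alcohol
Product: 14 4aβ,5β-epoxy-8aα-[(tert-butyldimethylsilyloxy)methyl]-7α,8α-(isopropylidenedioxy)-7β-methylcyclohexan-6β-ol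
Conditions: VO(acac)2 (5 mol %), t-BuOOH, CH2Cl2, 0 °C to rt
Reagents that add atoms: tert-butyl hydroperoxide, CC(C)(C)OO
Why: Hydroxyl-directed vanadium-catalysed epoxidation of a cyclic allylic alcohol, expected syn to the C6 hydroxyl; both new stereocentres are erased two steps later, so the facial outcome is not critical.

Step 10
Reactants: 14 epoxy alcohol
Product: 15 4aβ,5β-epoxy-8aα-[(tert-butyldimethylsilyloxy)methyl]-7α,8α-(isopropylidenedioxy)-7β-methylcyclohexan-6-one
Conditions: Dess–Martin periodinane, NaHCO3, CH2Cl2, 0 °C to rt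
Reagents that add atoms: none
Why: Dess–Martin oxidation of the secondary alcohol under buffered, neutral conditions that leave the epoxide, the acetal and the silyl ether alone.

Step 11
Reactants: 15 epoxy ketone
Product: 16 8aα-[(tert-butyldimethylsilyloxy)methyl]-7α,8α-(isopropylidenedioxy)-7β-methylcyclohexane-4a,6-dione
Conditions: Pd(PPh3)4 (5 mol %), 1,2-bis(diphenylphosphino)ethane (5 mol %), toluene, 80 °C
Reagents that add atoms: none
Why: Isomerisation of an α,β-epoxy ketone to a β-diketone catalysed by zerovalent palladium (oxidative addition at the C5–O bond, β-hydride elimination from C4a–H), a neutral process that should not disturb the C8a centre.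

Step 12
Reactants: 16 1,3-dione
Product: 17 5-chloro derivative of 16 (drawn as the 4a-enol)
Conditions: NCS (1.0 equiv), CH2Cl2, 0 °C to rt
Reagents that add atoms: N-chlorosuccinimide, O=C1CCC(=O)N1Cl
Why: Electrophilic chlorination of the 1,3-dione enol at C5, the only carbon between the two carbonyls, with one equivalent to stop at the monochloride.

Step 13
Reactants: 17 chloro-dione
Product: 18 8aα-[(tert-butyldimethylsilyloxy)methyl]-5-chloro-7α,8α-(isopropylidenedioxy)-7β-methyl-6-oxocyclohex-4a-en-4a-yl trifluoromethanesulfonate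
Conditions: Tf2O, Et3N, CH2Cl2, −78 °C
Reagents that add atoms: trifluoromethanesulfonic anhydride, O=S(=O)(OS(=O)(=O)C(F)(F)F)C(F)(F)F
Why: O-sulfonylation of the chloro-dione enolate (enol triflate formation), expected at the C4a oxygen because the C6 oxygen is flanked by the quaternary, oxygen-bearing C7.

Step 14
Reactants: 18 protected enol triflate
Product: 19 5-chloro-7α,8α-dihydroxy-8aα-(hydroxymethyl)-7β-methyl-6-oxocyclohex-4a-en-4a-yl trifluoromethanesulfonate
Conditions: TFA/H2O (9:1), 0 °C; toluene co-evaporation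
Reagents that add atoms: none
Why: Acid hydrolysis of the acetonide and the primary silyl ether at the stage of the acid-stable chloro enol triflate, so that the tertiary allylic alcohol of the side chain never meets acid.

Step 15
Reactants: 20 (R)-4-benzyl-3-propionyloxazolidin-2-one
Product: 21 (R)-4-benzyl-3-[(S)-2-methylpent-4-enoyl]oxazolidin-2-one
Conditions: NaHMDS, THF, −78 °C; allyl iodide, −78 to −45 °C
Reagents that add atoms: allyl iodide, C=CCI
Why: Evans alkylation: the chelated Z sodium enolate is attacked by allyl iodide on the face opposite the benzyl group, which should set the (S) centre that becomes C3'.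

Step 16
Reactants: 21 allylated imide
Product: 24 (S)-3-methyloxolan-2-one, via aldehyde imide 22 (not isolated), via hydroxy imide 23 (not isolated)
Conditions: O3, CH2Cl2, −78 °C; Me2S, to rt; then NaBH4, MeOH, 0 °C
Reagents that add atoms: ozone, [O-][O+]=O
Why: Ozonolysis of the terminal alkene, reduction of the aldehyde and lactonisation of the γ-hydroxy imide by intramolecular acyl transfer, which expels the oxazolidinone and leaves the α-methyl stereocentre untouched.

Step 17
Reactants: 24 lactone
Product: 25 (3S)-3-methyloxolan-2-ol (anomer mixture)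
Conditions: i-Bu2AlH (1.1 equiv), CH2Cl2, −78 °C
Reagents that add atoms: none
Why: Half-reduction of a γ-lactone to the lactol, whose tetrahedral aluminium alkoxide is stable at −78 °C.

Step 18
Reactants: 25 lactol
Product: 26 ethyl (2E,4S)-6-hydroxy-2,4-dimethylhex-2-enoate
Conditions: Ph3P=C(CH3)CO2Et, toluene, 80 °C
Reagents that add atoms: ethyl 2-(triphenylphosphoranylidene)propanoate, CCOC(=O)C(C)=P(c1ccccc1)(c1ccccc1)c1ccccc1
Why: Wittig olefination of the open hydroxy aldehyde form of the lactol with a stabilised ylide, which should give the E trisubstituted enoate under neutral conditions that spare the α-stereocentre.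

Step 19
Reactants: 26 hydroxy enoate
Product: 27 (2E,4S)-2,4-dimethylhex-2-ene-1,6-diol
Conditions: i-Bu2AlH (3.3 equiv), CH2Cl2, −78 to 0 °C
Reagents that add atoms: none
Why: 1,2-Reduction of the conjugated ester to the allylic alcohol, which i-Bu2AlH achieves without conjugate reduction.

Step 20
Reactants: 27 allylic diol
Product: 29 (2R)-2-[(2S,3S)-3-methyloxolan-2-yl]propane-1,2-diol, via epoxy diol 28 (not isolated)
Conditions: Ti(OiPr)4 (1.1 equiv), D-(−)-diethyl tartrate (1.3 equiv), t-BuOOH (anhydrous, 2 equiv), 4 Å molecular sieves, CH2Cl2, −25 °C; then 0 °C to rt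
Reagents that add atoms: tert-butyl hydroperoxide, CC(C)(C)OO
Why: Sharpless asymmetric epoxidation with D-(−)-tartrate should give the (2R,3R)-epoxide (the mirror-image sense to the (2S,3S)-epoxides that L-(+)-tartrate gives from E allylic alcohols), and titanium-assisted 5-exo opening at C3 by the remote hydroxyl with inversion then sets C2' (S) while the epoxide oxygen stays as the (R) tertiary carbinol.

Step 21
Reactants: 29 oxolane diol
Product: 30 (2S)-2-hydroxy-2-[(2S,3S)-3-methyloxolan-2-yl]propanal
Conditions: SO3·pyridine, DMSO, i-Pr2NEt, CH2Cl2, 0 °C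
Reagents that add atoms: none
Why: Parikh–Doering oxidation of the primary alcohol, which does not cleave the 1,2-diol and cannot epimerise the aldehyde because its α-carbon bears no hydrogen.

Step 22
Reactants: 30 α-hydroxy aldehyde
Product: 31 (2R,3E)-4-iodo-2-[(2S,3S)-3-methyloxolan-2-yl]but-3-en-2-ol
Conditions: CrCl2 (6 equiv), CHI3 (2 equiv), THF, 0 °C to rt
Reagents that add atoms: iodoform, IC(I)I
Why: Takai olefination, a non-basic chromium-mediated iodomethylenation that is E-selective for α-branched aldehydes and tolerates the free tertiary hydroxyl.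

Step 23
Reactants: 31 vinyl iodide
Product: 32 (2R,3E)-2-[(2S,3S)-3-methyloxolan-2-yl]hex-3-en-5-yn-2-ol
Conditions: HC≡CMgBr (3 equiv), ZnBr2 (3 equiv), THF, 0 °C; Pd(PPh3)4 (5 mol %), rt
Reagents that add atoms: ethynylmagnesium bromide, C#C[Mg]Br
Why: Negishi coupling of an alkenyl iodide with ethynylzinc bromide, which gives the terminal enyne directly with retention of the E geometry.

Step 24
Reactants: 19 triol enol triflate; 32 side-chain enyne
Product: 33 5-chloro-7α,8α-dihydroxy-8aα-(hydroxymethyl)-4a-[(3E,5R)-5-hydroxy-5-((2S,3S)-3-methyloxolan-2-yl)hex-3-en-1-ynyl]-7β-methylcyclohex-4a-en-6-one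
Conditions: PdCl2(PPh3)2 (5 mol %), CuI (10 mol %), i-Pr2NEt, THF, rt
Reagents that add atoms: none
Why: Sonogashira coupling of a β-triflyloxy enone with a terminal alkyne, in which the vinyl triflate reacts far faster than the vinyl chloride at C5 and free hydroxyls are tolerated.

Step 25
Reactants: 33 tetraol ynenone
Product: 34 (7R,8R,8aS)-5-chloro-7,8-dihydroxy-3-[(1E,3R)-3-hydroxy-3-((2S,3S)-3-methyloxolan-2-yl)but-1-enyl]-7-methyl-8,8a-dihydro-1H-isochromen-6(7H)-one
Conditions: Ph3PAuNTf2 (5 mol %), CH2Cl2, 0 °C to rt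
Reagents that add atoms: none
Why: 6-endo-dig hydroalkoxylation catalysed by monovalent gold: the C1 hydroxyl adds to C3, the δ-carbon of the ynenone, to give the conjugated pyran, while the C7 and C8 hydroxyls cannot reach the alkyne without a bridgehead alkene and the E alkene keeps the side-chain hydroxyl away.

## Compound list

1 | benzoic acid | OC(=O)c1ccccc1 | starting material
2 | (1S,2R)-1,2-dihydroxycyclohexa-3,5-diene-1-carboxylic acid | OC(=O)[C@]1(O)C=CC=C[C@H]1O | intermediate
3 | (3aS,7aR)-2,2-dimethyl-3a,7a-dihydro-1,3-benzodioxole-3a-carboxylic acid | OC(=O)[C@]12C=CC=C[C@H]1OC(C)(C)O2 | intermediate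
4 | [(3aR,7aR)-2,2-dimethyl-3a,7a-dihydro-1,3-benzodioxol-3a-yl]methanol | OC[C@]12C=CC=C[C@H]1OC(C)(C)O2 | intermediate
5 | trifluoromethanesulfonate of 4 (neopentyl triflate) | O=S(=O)(OC[C@]12C=CC=C[C@H]1OC(C)(C)O2)C(F)(F)F | intermediate
6 | (3aS,7aR)-2,2,3a-trimethyl-3a,7a-dihydro-1,3-benzodioxole | C[C@]12C=CC=C[C@H]1OC(C)(C)O2 | intermediate
7 | 6β,8aβ-epidioxy-7α,8α-(isopropylidenedioxy)-7β-methylcyclohex-4a-ene (peroxide bridge anti to the acetonide) | C[C@]12[C@@H]3OO[C@@H](C=C3)[C@H]1OC(C)(C)O2 | intermediate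
8 | 5β,6β-epoxy-7α,8α-(isopropylidenedioxy)-7β-methylcyclohex-4a(8a)-ene | C[C@]12[C@@H]3O[C@@H]3C=C[C@H]1OC(C)(C)O2 | intermediate
9 | (chloromethyl)isopropoxydimethylsilane | CC(C)O[Si](C)(C)CCl | starting material
10 | [(isopropoxydimethylsilyl)methyl]magnesium chloride | CC(C)O[Si](C)(C)C[Mg]Cl | intermediate
11 | 8aα-[(isopropoxydimethylsilyl)methyl]-7α,8α-(isopropylidenedioxy)-7β-methylcyclohex-4a-en-6β-ol | C[C@]12[C@H](O)C=C[C@@H](C[Si](C)(C)OC(C)C)[C@H]1OC(C)(C)O2 | intermediate
12 | 8aα-(hydroxymethyl)-7α,8α-(isopropylidenedioxy)-7β-methylcyclohex-4a-en-6β-ol | C[C@]12[C@H](O)C=C[C@@H](CO)[C@H]1OC(C)(C)O2 | intermediate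
13 | 8aα-[(tert-butyldimethylsilyloxy)methyl]-7α,8α-(isopropylidenedioxy)-7β-methylcyclohex-4a-en-6β-ol | C[C@]12[C@H](O)C=C[C@@H](CO[Si](C)(C)C(C)(C)C)[C@H]1OC(C)(C)O2 | intermediate
14 | 4aβ,5β-epoxy-8aα-[(tert-butyldimethylsilyloxy)methyl]-7α,8α-(isopropylidenedioxy)-7β-methylcyclohexan-6β-ol | C[C@]12[C@H](O)[C@@H]3O[C@@H]3[C@@H](CO[Si](C)(C)C(C)(C)C)[C@H]1OC(C)(C)O2 | intermediate
15 | 4aβ,5β-epoxy-8aα-[(tert-butyldimethylsilyloxy)methyl]-7α,8α-(isopropylidenedioxy)-7β-methylcyclohexan-6-one | C[C@]12C(=O)[C@@H]3O[C@@H]3[C@@H](CO[Si](C)(C)C(C)(C)C)[C@H]1OC(C)(C)O2 | intermediate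
16 | 8aα-[(tert-butyldimethylsilyloxy)methyl]-7α,8α-(isopropylidenedioxy)-7β-methylcyclohexane-4a,6-dione | C[C@]12C(=O)CC(=O)[C@@H](CO[Si](C)(C)C(C)(C)C)[C@H]1OC(C)(C)O2 | intermediate
17 | 5-chloro derivative of 16, 4a-enol form | C[C@]12C(=O)C(Cl)=C(O)[C@@H](CO[Si](C)(C)C(C)(C)C)[C@H]1OC(C)(C)O2 | intermediate
18 | 8aα-[(tert-butyldimethylsilyloxy)methyl]-5-chloro-7α,8α-(isopropylidenedioxy)-7β-methyl-6-oxocyclohex-4a-en-4a-yl trifluoromethanesulfonate | C[C@]12C(=O)C(Cl)=C(OS(=O)(=O)C(F)(F)F)[C@@H](CO[Si](C)(C)C(C)(C)C)[C@H]1OC(C)(C)O2 | intermediate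
19 | 5-chloro-7α,8α-dihydroxy-8aα-(hydroxymethyl)-7β-methyl-6-oxocyclohex-4a-en-4a-yl trifluoromethanesulfonate | C[C@]1(O)C(=O)C(Cl)=C(OS(=O)(=O)C(F)(F)F)[C@@H](CO)[C@H]1O | intermediate
20 | (R)-4-benzyl-3-propionyloxazolidin-2-one | CCC(=O)N1[C@H](Cc2ccccc2)COC1=O | starting material
21 | (R)-4-benzyl-3-[(S)-2-methylpent-4-enoyl]oxazolidin-2-one | C=CC[C@H](C)C(=O)N1[C@H](Cc2ccccc2)COC1=O | intermediate
22 | (R)-4-benzyl-3-[(S)-2-methyl-4-oxobutanoyl]oxazolidin-2-one | O=CC[C@H](C)C(=O)N1[C@H](Cc2ccccc2)COC1=O | intermediate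
23 | (R)-4-benzyl-3-[(S)-4-hydroxy-2-methylbutanoyl]oxazolidin-2-one | OCC[C@H](C)C(=O)N1[C@H](Cc2ccccc2)COC1=O | intermediate
24 | (S)-3-methyloxolan-2-one | C[C@H]1CCOC1=O | intermediate
25 | (3S)-3-methyloxolan-2-ol (anomer mixture) | C[C@H]1CCOC1O | intermediate
26 | ethyl (2E,4S)-6-hydroxy-2,4-dimethylhex-2-enoate | CCOC(=O)/C(C)=C/[C@@H](C)CCO | intermediate
27 | (2E,4S)-2,4-dimethylhex-2-ene-1,6-diol | OC/C(C)=C/[C@@H](C)CCO | intermediate
28 | [(2R,3R)-3-[(2S)-4-hydroxybutan-2-yl]-2-methyloxiran-2-yl]methanol | OC[C@@]1(C)O[C@@H]1[C@@H](C)CCO | intermediate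
29 | (2R)-2-[(2S,3S)-3-methyloxolan-2-yl]propane-1,2-diol | C[C@H]1CCO[C@@H]1[C@](C)(O)CO | intermediate
30 | (2S)-2-hydroxy-2-[(2S,3S)-3-methyloxolan-2-yl]propanal | C[C@H]1CCO[C@@H]1[C@](C)(O)C=O | intermediate
31 | (2R,3E)-4-iodo-2-[(2S,3S)-3-methyloxolan-2-yl]but-3-en-2-ol | C[C@H]1CCO[C@@H]1[C@](C)(O)/C=C/I | intermediate
32 | (2R,3E)-2-[(2S,3S)-3-methyloxolan-2-yl]hex-3-en-5-yn-2-ol | C[C@H]1CCO[C@@H]1[C@](C)(O)/C=C/C#C | intermediate
33 | 5-chloro-7α,8α-dihydroxy-8aα-(hydroxymethyl)-4a-[(3E,5R)-5-hydroxy-5-((2S,3S)-3-methyloxolan-2-yl)hex-3-en-1-ynyl]-7β-methylcyclohex-4a-en-6-one | C[C@]1(O)C(=O)C(Cl)=C(C#C/C=C/[C@@](C)(O)[C@H]2OCC[C@@H]2C)[C@@H](CO)[C@H]1O | intermediate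
34 | (7R,8R,8aS)-5-chloro-7,8-dihydroxy-3-[(1E,3R)-3-hydroxy-3-((2S,3S)-3-methyloxolan-2-yl)but-1-enyl]-7-methyl-8,8a-dihydro-1H-isochromen-6(7H)-one | C[C@H]1CCO[C@@H]1[C@](C)(O)/C=C/C1=CC2=C(Cl)C(=O)[C@](C)(O)[C@H](O)[C@@H]2CO1 | target

## Count and risks

Total step count: 25. Longest linear sequence: 16 steps (steps 1 to 14, then 24 and 25); the side-chain branch is steps 15 to 23.

Steps most likely to fail:

Step 7. The copper-catalysed opening may suffer from direct SN2 attack at the allylic epoxide carbon C5 competing with attack at C8a, or from slow delivery to the α face of C8a beside the dioxolane. The fallback sets out from endoperoxide 7 and comes back at diol 12, and sets C8a by reagent approach to the open β face instead. Kornblum–DeLaMare rearrangement of 7 (Et3N, CH2Cl2, 0 °C), in which the base should remove the more accessible bridgehead hydrogen on C8a, would give the 6β-hydroxy-4a-en-8a-one, hydroxy enone F1. Silylation (TBSOTf, 2,6-lutidine) would give silyl ether F2, and Wittig methylenation (Ph3P=CH2, THF, −78 to 0 °C) the exocyclic diene F3. Hydroboration of the 1,1-disubstituted terminus with 9-BBN, then NaOH/H2O2, should occur from the β face, anti to the C8 oxygen; this puts hydrogen on C8a (β) and leaves the CH2OH on the α face, primary alcohol F4. Bu4NF then gives 12.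

Step 6. The phosphine may attack the other peroxide oxygen, which would place the epoxide at C4a–C8a instead of C5–C6. The fallback sets out from alcohol 4 and comes back at vinyl epoxide 8, and uses hydroxyl direction before the carboxyl carbon is reduced. With VO(acac)2 and t-BuOOH the homoallylic CH2OH on C7 (β) should direct oxygen to the neighbouring C5=C6 alkene on the β face, giving epoxy alcohol F5. Tf2O and pyridine at −78 °C would give epoxy triflate F6, and Bu4NBH4 in CH2Cl2 should displace the primary triflate by hydride without opening the epoxide, giving 8.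

Step 13. Sulfonylation may occur at the C6 oxygen in competition with the C4a oxygen (poor regioselectivity of enol triflate formation). The fallback sets out from allylic alcohol 13 and comes back at tetraol ynenone 33, and fixes the regiochemistry by adding the alkyne carbon to C4a before chlorine is introduced. MnO2 oxidation gives enone F7. Nickel-catalysed conjugate addition of Me3SiC≡CAlMe2 (Ni(acac)2, i-Bu2AlH, Et2O, −5 °C) gives β-alkynyl ketone F8. The ketone can enolise only toward C5, so two successive enolate chlorinations (LiN(SiMe3)2, then NCS, twice) give dichloro ketone F9, and DBU eliminates HCl across C5–C4a to give the silylethynyl chloroenone F10. K2CO3 in MeOH at 0 °C removes the alkyne silyl group, giving terminal alkyne F11. Sonogashira coupling with vinyl iodide 31 (PdCl2(PPh3)2, CuI, i-Pr2NEt) gives the protected ynenone F12. A short treatment with TFA/H2O at 0 °C removes the acetonide and the silyl ether to give 33.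

Further compounds
F1 | step 7 | 6β-hydroxy-7α,8α-(isopropylidenedioxy)-7β-methylcyclohex-4a-en-8a-one | C[C@]12[C@H](O)C=CC(=O)[C@H]1OC(C)(C)O2
F2 | step 7 | 6β-(tert-butyldimethylsilyloxy)-7α,8α-(isopropylidenedioxy)-7β-methylcyclohex-4a-en-8a-one | C[C@]12[C@H](O[Si](C)(C)C(C)(C)C)C=CC(=O)[C@H]1OC(C)(C)O2
F3 | step 7 | 6β-(tert-butyldimethylsilyloxy)-7α,8α-(isopropylidenedioxy)-7β-methyl-8a-methylidenecyclohex-4a-ene | C[C@]12[C@H](O[Si](C)(C)C(C)(C)C)C=CC(=C)[C@H]1OC(C)(C)O2
F4 | step 7 | [6β-(tert-butyldimethylsilyloxy)-7α,8α-(isopropylidenedioxy)-7β-methylcyclohex-4a-en-8aα-yl]methanol | C[C@]12[C@H](O[Si](C)(C)C(C)(C)C)C=C[C@@H](CO)[C@H]1OC(C)(C)O2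
F5 | step 6 | [5β,6β-epoxy-7α,8α-(isopropylidenedioxy)cyclohex-4a(8a)-en-7β-yl]methanol | OC[C@]12[C@@H]3O[C@@H]3C=C[C@H]1OC(C)(C)O2
F6 | step 6 | trifluoromethanesulfonate of F5 | O=S(=O)(OC[C@]12[C@@H]3O[C@@H]3C=C[C@H]1OC(C)(C)O2)C(F)(F)F
F7 | step 13 | 8aα-[(tert-butyldimethylsilyloxy)methyl]-7α,8α-(isopropylidenedioxy)-7β-methylcyclohex-4a-en-6-one | C[C@]12C(=O)C=C[C@@H](CO[Si](C)(C)C(C)(C)C)[C@H]1OC(C)(C)O2
F8 | step 13 | 8aα-[(tert-butyldimethylsilyloxy)methyl]-7α,8α-(isopropylidenedioxy)-7β-methyl-4a-[(trimethylsilyl)ethynyl]cyclohexan-6-one (C4a configuration not defined) | C[C@]12C(=O)CC(C#C[Si](C)(C)C)[C@@H](CO[Si](C)(C)C(C)(C)C)[C@H]1OC(C)(C)O2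
F9 | step 13 | 5,5-dichloro derivative of F8 | C[C@]12C(=O)C(Cl)(Cl)C(C#C[Si](C)(C)C)[C@@H](CO[Si](C)(C)C(C)(C)C)[C@H]1OC(C)(C)O2
F10 | step 13 | 8aα-[(tert-butyldimethylsilyloxy)methyl]-5-chloro-7α,8α-(isopropylidenedioxy)-7β-methyl-4a-[(trimethylsilyl)ethynyl]cyclohex-4a-en-6-one | C[C@]12C(=O)C(Cl)=C(C#C[Si](C)(C)C)[C@@H](CO[Si](C)(C)C(C)(C)C)[C@H]1OC(C)(C)O2
F11 | step 13 | 8aα-[(tert-butyldimethylsilyloxy)methyl]-5-chloro-4a-ethynyl-7α,8α-(isopropylidenedioxy)-7β-methylcyclohex-4a-en-6-one | C[C@]12C(=O)C(Cl)=C(C#C)[C@@H](CO[Si](C)(C)C(C)(C)C)[C@H]1OC(C)(C)O2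
F12 | step 13 | acetonide and C1 tert-butyldimethylsilyl ether of 33 | C[C@]12C(=O)C(Cl)=C(C#C/C=C/[C@@](C)(O)[C@H]3OCC[C@@H]3C)[C@@H](CO[Si](C)(C)C(C)(C)C)[C@H]1OC(C)(C)O2
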